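**Retrosynthetic overview**
- Glyinflanin C ⇒ its isomeric B-ring aryl 1,1-dimethylallyl ether, by an aromatic Claisen rearrangement as the last step. This ether is the only phenol protection in the route and also the prenyl source.
- The 1,3-diketone ⇒ crossed Claisen condensation of 6-acetyl-7-hydroxy-2,2-dimethylchromene with methyl 4-(1,1-dimethylallyloxy)benzoate, which comes from methylparaben.
- The acetylchromene ⇒ C2v-symmetric 4,6-diacetylresorcinol plus acetone in a one-pot desymmetrisation: mono-enolisation, aldol, enolate-masked reduction, then o-quinone methide/oxa-6π closure. The symmetry of the precursor fixes the linear 6,7-fusion, which direct chromenylation of resacetophenone does not give.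
- Rings: both benzene rings are bought. The pyran is the only ring built (step 1).

Assumption: the target SMILES has no stereocentre and no stereogenic double bond, so the compound is achiral and there is no enantiomer to select. The diketone is drawn as the diketo tautomer although it is largely enolised.

**Step 1**
Reactants: 1 4,6-diacetylresorcinol; 2 acetone
Product: 8 1-(7-hydroxy-2,2-dimethyl-2H-chromen-6-yl)ethan-1-one (eupatoriochromene), via trilithium bis-phenoxide mono-enolate 3 (not isolated), via trilithium aldolate 4 (not isolated), via tetralithium enolate-masked aldolate 5 (not isolated), via racemic benzylic/tertiary diol 6 (not isolated), via vinyl o-quinone methide 7 (not isolated)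
Conditions: LDA (3.05 equiv), THF, −78 → −30 °C; 2 (1.05 equiv), −78 °C; LDA (1.2 equiv), −78 °C; DIBAL-H (3 equiv), −78 → −40 °C; 2 M HCl, 0 → 45 °C (one pot)
Reagents that add atoms: acetone (= 2), CC(C)=O
Why: Proposed new method: taking a third proton from the dilithium bis-phenoxide of 1 is much easier than taking a fourth, so three equivalents of LDA enolise only one of the two equivalent acetyl groups (3, symmetry broken by charge rather than by statistics); this enolate adds to acetone in a kinetic lithium aldol (4), the untouched acetyl is then hidden as its enolate by deprotonation at the free CH3 rather than at the hindered CH2 next to the alkoxide (5), DIBAL-H bound to the alkoxide as an ate complex finds only one C=O to reduce, and acid takes diol 6 through loss of two waters to the dearomatised o-quinone methide 7, whose oxa-6π electrocyclisation rearomatises to the chromene; the closest known reaction types are phenoxide/enolate polyanion chemistry of o-hydroxyacetophenones, in-situ enolate protection of a ketone during hydride reduction, and chromene formation from o-hydroxybenzylic alcohols through o-quinone methides, and the carbinol centre of 6 is racemic and is destroyed.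

**Step 2**
Reactants: 9 methyl 4-hydroxybenzoate (methylparaben); 10 tert-butyl (2-methylbut-3-en-2-yl) carbonate
Product: 11 methyl 4-[(2-methylbut-3-en-2-yl)oxy]benzoate
Conditions: Pd(PPh3)4 (3 mol%), THF, 0 °C, 3 h
Reagents that add atoms: tert-butyl (2-methylbut-3-en-2-yl) carbonate (= 10), C=CC(C)(C)OC(=O)OC(C)(C)C
Why: Tsuji–Trost O-allylation, in which decarboxylative ionisation of 10 gives a 1,1-dimethyl-π-allylpalladium cation and tert-butoxide that deprotonates 9, and under kinetic control at 0 °C the phenoxide attacks the more substituted allyl terminus to give the tertiary ether before Pd can isomerise it to the linear prenyl ether.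

**Step 3**
Reactants: 8 eupatoriochromene; 11 methyl 4-[(2-methylbut-3-en-2-yl)oxy]benzoate
Product: 13 1-(7-hydroxy-2,2-dimethyl-2H-chromen-6-yl)-3-{4-[(2-methylbut-3-en-2-yl)oxy]phenyl}propane-1,3-dione, via disodium phenoxide/enolate of 8 12 (not isolated)
Conditions: NaH (4 equiv), THF, reflux, 3 h; AcOH, 0 °C
Reagents that add atoms: none
Why: Crossed Claisen condensation in which dianion 12 acylates at carbon with the non-enolisable ester 11 (any O-acylation funnels to the same product by Baker–Venkataraman acyl shift) and irreversible diketonate formation drives it, while the chromene and the tertiary allyl ether are inert to base and 66 °C is well below the onset of the [3,3] shift.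

**Step 4**
Reactants: 13 the 1,1-dimethylallyl ether diketone
Product: 15 glyinflanin C, via racemic ortho-dienone 14 (not isolated)
Conditions: PhNEt2, 150 °C, 3 h, Ar
Reagents that add atoms: none
Why: Aromatic Claisen rearrangement, in which the [3,3] shift inverts the allyl unit so the 1,1-dimethylallyl ether arrives as a prenyl group on one of the two equivalent ortho carbons (para is blocked) to give dienone 14, which tautomerises to the free phenol; the gem-dimethyl group lowers the temperature to about 150 °C, where the chromene and chelated diketone survive, the amine solvent buffers acid traces that would close a flavone or chroman, and the step is a pure isomerisation that leaves no stereocentre.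

**Compound list**
1 | 4,6-diacetylresorcinol, 1,1'-(4,6-dihydroxybenzene-1,3-diyl)diethanone | CC(=O)c1cc(C(C)=O)c(O)cc1O | starting material
2 | acetone | CC(C)=O | starting material
3 | trilithium 4-acetyl-6-(1-oxidoethenyl)benzene-1,3-diolate | [Li+].[Li+].[Li+].C=C([O-])c1cc(C(C)=O)c([O-])cc1[O-] | intermediate
4 | trilithium salt (two phenoxides, tertiary alkoxide) of 1-(5-acetyl-2,4-dihydroxyphenyl)-3-hydroxy-3-methylbutan-1-one | [Li+].[Li+].[Li+].CC(=O)c1cc(C(=O)CC(C)(C)[O-])c([O-])cc1[O-] | intermediate
5 | tetralithium salt of the same aldol with the remaining acetyl as its enolate | [Li+].[Li+].[Li+].[Li+].C=C([O-])c1cc(C(=O)CC(C)(C)[O-])c([O-])cc1[O-] | intermediate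
6 | 1-[5-(1,3-dihydroxy-3-methylbutyl)-2,4-dihydroxyphenyl]ethan-1-one, racemic | CC(=O)c1cc(C(O)CC(C)(C)O)c(O)cc1O | intermediate
7 | 4-acetyl-3-hydroxy-6-(3-methylbut-2-en-1-ylidene)cyclohexa-2,4-dien-1-one, E/Z not defined | CC(=O)C1=CC(=CC=C(C)C)C(=O)C=C1O | intermediate
8 | 1-(7-hydroxy-2,2-dimethyl-2H-chromen-6-yl)ethan-1-one (eupatoriochromene) | CC(=O)c1cc2c(cc1O)OC(C)(C)C=C2 | intermediate
9 | methyl 4-hydroxybenzoate | COC(=O)c1ccc(O)cc1 | starting material
10 | tert-butyl (2-methylbut-3-en-2-yl) carbonate | C=CC(C)(C)OC(=O)OC(C)(C)C | starting material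
11 | methyl 4-[(2-methylbut-3-en-2-yl)oxy]benzoate | C=CC(C)(C)Oc1ccc(C(=O)OC)cc1 | intermediate
12 | disodium 2,2-dimethyl-6-(1-oxidoethenyl)-2H-chromen-7-olate | [Na+].[Na+].C=C([O-])c1cc2c(cc1[O-])OC(C)(C)C=C2 | intermediate
13 | 1-(7-hydroxy-2,2-dimethyl-2H-chromen-6-yl)-3-{4-[(2-methylbut-3-en-2-yl)oxy]phenyl}propane-1,3-dione | C=CC(C)(C)Oc1ccc(C(=O)CC(=O)c2cc3c(cc2O)OC(C)(C)C=C3)cc1 | intermediate
14 | 1-(7-hydroxy-2,2-dimethyl-2H-chromen-6-yl)-3-[3-(3-methylbut-2-en-1-yl)-4-oxocyclohexa-1,5-dien-1-yl]propane-1,3-dione, racemic | CC(C)=CCC1C=C(C(=O)CC(=O)c2cc3c(cc2O)OC(C)(C)C=C3)C=CC1=O | intermediate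
15 | glyinflanin C, 1-(7-hydroxy-2,2-dimethyl-2H-chromen-6-yl)-3-[4-hydroxy-3-(3-methylbut-2-en-1-yl)phenyl]propane-1,3-dione (achiral) | CC(C)=CCc1cc(C(=O)CC(=O)c2cc3c(cc2O)OC(C)(C)C=C3)ccc1O | target

**Total step count:** 4.
**Longest linear sequence:** 3 (steps 1, 3, 4, or steps 2, 3, 4).

**Steps most likely to fail**

Step 1 is the riskiest. The risks are incomplete or unselective enolisation, retro-aldol of 4, and over-reduction to the chroman through a quinone methide. The fallback sets out from 1 and 2 and returns at 8. It gives up the kinetic lithium aldol and closes the pyran first by a pyrrolidine-mediated Kabbe annulation of 1 with one equivalent of 2 (MeOH, rt → 60 °C). This gives isolable 6-acetyl-7-hydroxy-2,2-dimethylchroman-4-one F1. LDA (2.2 equiv) and TMSCl at −78 °C then mask the acetyl covalently as 2,2-dimethyl-7-(trimethylsilyloxy)-6-[1-(trimethylsilyloxy)ethenyl]chroman-4-one F2. DIBAL-H in toluene at −78 °C reduces the only ketone left, giving racemic 2,2-dimethyl-7-(trimethylsilyloxy)-6-[1-(trimethylsilyloxy)ethenyl]chroman-4-ol F3. Treatment with 1 M HCl in THF strips both silyl groups and dehydrates to 8.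

Step 4 is next. The risks are thermal flavone closure of the o-hydroxy diketone and loss of isoprene from the tertiary ether. The fallback sets out from 11 and returns at 15. It carries out the [3,3] shift on the simple ester: 11 in PhNEt2 at 180 °C gives methyl 4-hydroxy-3-(3-methylbut-2-en-1-yl)benzoate F4. TBSCl and imidazole in DMF give methyl 4-[(tert-butyldimethylsilyl)oxy]-3-(3-methylbut-2-en-1-yl)benzoate F5. Condensation with 8 (LiHMDS, 3.3 equiv, THF, −78 °C → rt) gives 1-{4-[(tert-butyldimethylsilyl)oxy]-3-(3-methylbut-2-en-1-yl)phenyl}-3-(7-hydroxy-2,2-dimethyl-2H-chromen-6-yl)propane-1,3-dione F6. TBAF/AcOH in THF at 0 °C then releases 15.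

Step 2 is third. The risk is that the fairly acidic phenol lets Pd re-ionise the product and drift to the linear prenyl ether. The fallback sets out from 9 and returns at 11. It builds the tertiary C–O bond at the alkyne level by copper-catalysed propargylation with 3-chloro-3-methylbut-1-yne (CuCl2 cat., DBU, MeCN, 0 °C). This gives methyl 4-[(2-methylbut-3-yn-2-yl)oxy]benzoate F7. Lindlar semihydrogenation (H2, Pd/CaCO3–Pb, quinoline, EtOAc) then gives 11.

**Further compounds**
F1 | step 1 | 6-acetyl-7-hydroxy-2,2-dimethylchroman-4-one | CC(=O)c1cc2c(cc1O)OC(C)(C)CC2=O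
F2 | step 1 | 2,2-dimethyl-7-(trimethylsilyloxy)-6-[1-(trimethylsilyloxy)ethenyl]chroman-4-one | C=C(O[Si](C)(C)C)c1cc2c(cc1O[Si](C)(C)C)OC(C)(C)CC2=O
F3 | step 1 | 2,2-dimethyl-7-(trimethylsilyloxy)-6-[1-(trimethylsilyloxy)ethenyl]chroman-4-ol, racemic | C=C(O[Si](C)(C)C)c1cc2c(cc1O[Si](C)(C)C)OC(C)(C)CC2O
F4 | step 4 | methyl 4-hydroxy-3-(3-methylbut-2-en-1-yl)benzoate | COC(=O)c1ccc(O)c(CC=C(C)C)c1
F5 | step 4 | methyl 4-[(tert-butyldimethylsilyl)oxy]-3-(3-methylbut-2-en-1-yl)benzoate | COC(=O)c1ccc(O[Si](C)(C)C(C)(C)C)c(CC=C(C)C)c1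
F6 | step 4 | 1-{4-[(tert-butyldimethylsilyl)oxy]-3-(3-methylbut-2-en-1-yl)phenyl}-3-(7-hydroxy-2,2-dimethyl-2H-chromen-6-yl)propane-1,3-dione | CC(C)=CCc1cc(C(=O)CC(=O)c2cc3c(cc2O)OC(C)(C)C=C3)ccc1O[Si](C)(C)C(C)(C)C
F7 | step 2 | methyl 4-[(2-methylbut-3-yn-2-yl)oxy]benzoate | C#CC(C)(C)Oc1ccc(C(=O)OC)cc1
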